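## Structural features

The target is a cyclised diarylheptanoid: a tetrahydropyran (O1, C2–C6) whose C2 carries ring A (3,4-dihydroxy-5-methoxyphenyl), whose C4 carries a secondary hydroxyl and whose C6 carries a two-carbon arm to ring B (4-hydroxyphenyl). The stereocentres C2, C4 and C6 stand in a 1,3,5-relationship and are all-cis, (2S,4R,6S), so every substituent is equatorial in the chair; opened at O1–C2, C4 and C6 correspond to an anti (3S,5S)-1,3-diol of a linear heptane. Fragile points are the catechol of ring A (oxidised to an ortho-quinone by air or any oxidant), the O1–C2 bond (benzylic and para to a phenol, so open to acid ionisation and hydrogenolysis) and the single methyl ether, which must survive while three phenols are set free. The carbon skeleton is not the problem, since seven unbranched carbons link two arenes. The real difficulty is threefold: absolute control of two carbinol centres far from any directing group, stereocontrol at the benzylic ring carbon C2, and the distinction of the two neighbouring phenolic oxygens of ring A. The key step exploits the 4-hydroxyl of ring A being para to C2: in an open-chain precursor C2 is a methylene para to a phenol flanked by two alkoxy groups, which two-electron oxidation turns into a quinone methide carbon, and the hydroxyl on C6 (the future O1) sits at the right distance to add to it and close the six-membered ring.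

## Logic of the disconnections

**17 ⇒ 16.** Two phenolic O–H bonds (meta-oxygen of ring A, oxygen of ring B) are replaced by O–benzyl bonds. A free catechol and a second free phenol would not survive the ring-closing oxidation; benzyl ethers are inert to it and leave in one neutral operation. Nothing is gained in skeleton, but every later step becomes chemoselective. The forward step must cleave two aryl benzyl ethers without breaking the benzylic O1–C2 bond or the methyl ether.

**16 ⇒ 14 (through 15).** The O1–C2 bond is cut. C2 is the only position para to a free phenol, so the ring oxygen can be delivered to it after oxidation to 15. The cut removes the ring and the C2 stereocentre and leaves an acyclic anti-diol with two stereocentres. The forward step must oxidise only the benzylic methylene of ring A, close through the C5 hydroxyl and not the C3 hydroxyl, and place the aryl group equatorial.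

**14 ⇒ 11 (through 12 and 13).** The two carbinol C–H bonds are removed, turning both C–O bonds into carbonyl groups. An anti-1,3-diol is the natural product of a catalyst-controlled double hydrogenation of a 1,3-diketone, so both stereocentres vanish at once and an achiral precursor remains. The forward step needs a catalyst that fixes the first carbinol, controls the second as well, and ignores aryl benzyl ethers and a free phenol.

**11 ⇒ 10.** A double bond is introduced between C1 and C2. The saturated link to ring A is not accessible from simple parts, whereas an alkene conjugated to the carbonyl is accessible by condensation. The forward hydrogenation must saturate this alkene but spare two benzyl ethers and the carbonyl groups.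

**10 ⇒ 4 + 7.** The C1=C2 bond is cut as an aldol-type condensation between the terminal methyl of 4 and the formyl group of 7. This is the convergent cut: a one-carbon ring A unit and a six-carbon ring B unit. Ring A enters at the benzaldehyde oxidation level and its para-phenol is tolerated, so it never needs a mask. The forward step must react at the terminal methyl and not at the central carbon or the C5 methylene.

**4 ⇒ 1 + 2 (through 3).** The bond between the benzylic carbon of ring B and the chain (C6–C7 in heptane numbering) is cut. Both pieces are simple and the ring B phenol arrives already benzylated. The forward alkylation must occur once, at a terminal carbon of 1.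

**7 ⇒ 5 (through 6).** The O–benzyl bond at the meta-oxygen of ring A is cut. The two neighbouring phenols of 5 differ in acidity because only one is para to the formyl group; that difference is the handle. The forward step must benzylate the less acidic oxygen and leave the para-oxygen free.

## Other disconnections considered

**Alternative 1:** The chain is cut on both sides of C4 (C3–C4 and C4–C5) and the ring is left open. In the forward sense the lithium anion of the silyl dithiane A1 opens the alkyl epoxide A2 at its CH2; the alkoxide takes the silyl group from carbon (1,4-Brook rearrangement), and the regenerated dithiane anion opens the aryl oxirane A3 at its CH2 to give A4.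
- In its favour: three components are joined in one flask and two skeletal C–C bonds are made, where the chosen key step makes none; on bonds built per operation it is the better plan. Ring A is uniformly benzylated, so no regioselective monobenzylation is needed and no phenol faces an oxidant; on protecting-group simplicity it is also better.
- Against it here: A4 has neither the ring nor the C4 stereocentre. Still to come are dithioketal removal beside electron-rich arenes, a 1,3-anti reduction of a ketone flanked by two β-oxygens, ring closure at the benzylic carbinol, desilylation and hydrogenolysis, with sulfur residues a concern for the palladium catalyst. The closure would most plausibly go through a benzylic cation, so the configuration brought in by A3 is discarded and the all-cis ring rests on the same thermodynamic preference as in the chosen plan. A3 is an electron-rich styrene oxide that may open at the benzylic carbon or rearrange.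
- Comparison: anionic, cryogenic chemistry against a mild oxidation at room temperature; with about three steps per epoxide and five after the coupling, roughly twice the seven steps of the chosen route.

**Alternative 2:** The cut is O1–C6, with transposition of the C6–C8 allyl unit. In A5, PdCl2(MeCN)2 (divalent palladium) activates the E-alkene, the C2 hydroxyl adds to C6 on the face set by the C8 hydroxyl (syn SN2′ course, which requires the R carbinol at C8, heptane C7), and loss of that hydroxyl gives the styryl pyran A6.
- In its favour: C6 is set stereospecifically under kinetic control. Where a ring has no strong thermodynamic bias this is the better control element; here, with all groups equatorial, both plans should reach the same isomer and are equal on this point. All phenols are benzyl ethers, the step is catalytic and redox-neutral, and one final hydrogenation would saturate the alkene and remove the benzyl ethers together.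
- Against it here: A5 needs three separately made carbinol stereocentres (C2, C4, C8), one of which is consumed. Both the C2 and C8 carbinols are benzylic on oxygenated rings (C8 also allylic) and can ionise with a Lewis-acidic palladium salt, which would erode the chirality transfer. In A6 the O1–C6 bond is allylic, so the last hydrogenation must saturate the alkene before it cleaves that bond. A silyl ether must also be removed.
- Comparison: three stereocentres made one by one against two made in one hydrogenation; at least twelve steps against seven.

**Alternative 3:** The cut is C2–C3, a carbon–carbon bond of the ring. Me2AlCl ionises the enol acetal A7 at the C–O bond to the enol oxygen; the aryl-stabilised oxocarbenium ion and the tethered aluminium enolate recombine through a chair with both substituents equatorial and give the cis-pyranone A8 (Petasis–Ferrier rearrangement).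
- In its favour: 2,6-cis control from a single stereocentre (C6) is reliable and the ring closure forms a C–C bond. Ring A enters at the aldehyde oxidation level, as in the chosen plan (equal), with uniform benzyl protection (better). The asymmetric effort is equal: one enantioselective reduction.
- Against it here: A7 would take about six steps, including a carbonyl methylenation with Cp2TiMe2. The tri-oxygenated aryl group stabilises the oxocarbenium ion strongly, which may slow the C–C closure, and the aluminium Lewis acid may attack a benzyl ether. A8 still needs a diastereoselective ketone reduction, so C4 is a separate stereochemical event, before hydrogenolysis.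
- Comparison: ten to eleven steps against seven, and three stereocontrol events against two.

Key step: step 6

Remark on numbering: open-chain compounds carry heptane locants (C1 next to ring A, C7 next to ring B); heptane C1, C3 and C5 become pyran C2, C4 and C6.

Remark on the structures: 14 and 16 were checked atom by atom against 17. The anti (3S,5S) diol and the all-cis (2S,4R,6S) pyran have the same spatial arrangement at the two carbinol carbons; the change from S to R at the carbinol that stays free is a change of CIP ranking only, so neither structure needs correction. What is improved is the way to 14: its para-phenol is carried free from the first step on ring A, so no masking and unmasking is needed, and the S ligand is specified in RuCl2[(S)-BINAP] because it is the one that leads to the (3S,5S) diol.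

Remark (assumptions): 1, 2 and 5 are taken as commercial; β-diketones 4, 10 and 11 are drawn as diketo tautomers although largely enolised; the borate species 8 and 9 are drawn in their simplest defined form.

## Route

**Step 1**
Reactants: 1 pentane-2,4-dione; 2 4-(benzyloxy)benzyl chloride
Product: 4 6-[4-(benzyloxy)phenyl]hexane-2,4-dione, via dilithium dianion of pentane-2,4-dione 3 (not isolated)
Conditions: LiN(i-Pr)2 (2.1 equiv), THF, −78 to 0 °C; 2 (0.9 equiv), 0 °C; aq NH4Cl
Reagents that add atoms: none
Why: γ-Alkylation of a β-diketone dianion: the second deprotonation takes place at a terminal methyl, and that terminal carbanion is far more nucleophilic than the central enolate carbon, so the benzylic chloride is attacked by C1 only; keeping the halide as limiting reagent suppresses double alkylation.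

**Step 2**
Reactants: 5 3,4-dihydroxy-5-methoxybenzaldehyde
Product: 7 3-(benzyloxy)-4-hydroxy-5-methoxybenzaldehyde, via disodium catecholate of the aldehyde 6 (not isolated)
Conditions: NaH (2.2 equiv), DMSO, 20 °C; BnBr (1.0 equiv), 20 °C; aq HCl
Reagents that add atoms: benzyl bromide, BrCc1ccccc1
Why: Regioselective mono-O-alkylation of a catecholate dianion (Williamson ether synthesis): in 6 the 4-oxide is delocalised into the para-formyl group and flanked by two ortho substituents, whereas the 3-oxide is the more basic and more nucleophilic site, so one equivalent of benzyl bromide should go to O3 and leave the para-hydroxyl free after acidification.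

**Step 3**
Reactants: 4 6-[4-(benzyloxy)phenyl]hexane-2,4-dione; 7 3-(benzyloxy)-4-hydroxy-5-methoxybenzaldehyde
Product: 10 (E)-1-[3-(benzyloxy)-4-hydroxy-5-methoxyphenyl]-7-[4-(benzyloxy)phenyl]hept-1-ene-3,5-dione, via dibutoxyboron chelate of the diketone 8 (not isolated), via dibutoxyboron chelate of the enedione 9 (not isolated)
Conditions: B2O3 (0.7 equiv), EtOAc, 75 °C; 7, B(OnBu)3 (2 equiv); n-BuNH2 (0.3 equiv), 75 °C; 0.4 M aq HCl, 60 °C
Reagents that add atoms: none
Why: Boron-templated aldol condensation of the Pabon type: chelation of the 1,3-dicarbonyl unit in 8 blocks Knoevenagel reaction at the central carbon and activates the terminal methyl, which condenses with the iminium form of 7 and dehydrates to the E-styryl chelate 9, released as 10 by dilute acid. Vanillin-type aldehydes with a free para-phenol are standard partners, and the methyl should react in preference to the more hindered C5 methylene.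

**Step 4**
Reactants: 10 (E)-1-[3-(benzyloxy)-4-hydroxy-5-methoxyphenyl]-7-[4-(benzyloxy)phenyl]hept-1-ene-3,5-dione
Product: 11 1-[3-(benzyloxy)-4-hydroxy-5-methoxyphenyl]-7-[4-(benzyloxy)phenyl]heptane-3,5-dione
Conditions: H2 (1 atm), 10% Pd/C, Ph2S (0.01 equiv), EtOAc, 23 °C
Reagents that add atoms: none
Why: Chemoselective heterogeneous hydrogenation: Pd/C partly poisoned by diphenyl sulfide still saturates a conjugated disubstituted alkene but should no longer hydrogenolyse aryl benzyl ethers or reduce the enolised diketone; no stereocentre is formed.

**Step 5**
Reactants: 11 1-[3-(benzyloxy)-4-hydroxy-5-methoxyphenyl]-7-[4-(benzyloxy)phenyl]heptane-3,5-dione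
Product: 14 (3S,5S)-1-[3-(benzyloxy)-4-hydroxy-5-methoxyphenyl]-7-[4-(benzyloxy)phenyl]heptane-3,5-diol, via (5S)-5-hydroxy-3-ketone 12 (not isolated), via (3S)-3-hydroxy-5-ketone 13 (not isolated)
Conditions: H2 (50 atm), RuCl2[(S)-BINAP] (1 mol %), MeOH–CH2Cl2, 50 °C
Reagents that add atoms: none
Why: Noyori asymmetric hydrogenation of a β-diketone: the keto form binds ruthenium as a chelate through the second carbonyl, the S ligand sets the first carbinol as S in 12 or 13, and the second, catalyst-controlled reduction of the β-hydroxy ketone gives the anti (3S,5S) diol, the minor enantiomer of the first stage being diverted into the syn diastereomer. Aryl benzyl ethers, arenes and the free phenol are inert to this homogeneous catalyst.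

**Step 6**
Reactants: 14 (3S,5S)-1-[3-(benzyloxy)-4-hydroxy-5-methoxyphenyl]-7-[4-(benzyloxy)phenyl]heptane-3,5-diol
Product: 16 (2S,4R,6S)-2-[3-(benzyloxy)-4-hydroxy-5-methoxyphenyl]-6-{2-[4-(benzyloxy)phenyl]ethyl}tetrahydro-2H-pyran-4-ol, via para-quinone methide 15 (not isolated)
Conditions: Ag2O (1.5 equiv), 4 Å MS, CH2Cl2 (0.01 M), 23 °C, dark; filter; PPTS (5 mol %), 23 °C
Reagents that add atoms: none
Why: Ag2O, an oxide of monovalent silver, takes two electrons and two protons from the 2,6-dialkoxyphenol of 14 (phenoxyl radical, then loss of a benzylic hydrogen) and gives the para-quinone methide 15, a vinylogous enone whose exocyclic carbon is the future C2. The C5 hydroxyl adds to that carbon in an oxa-1,6-conjugate addition and the ring regains aromaticity as the phenol; the mild acid completes this addition for any 15 that persists. The closest known reaction type is the silver oxide oxidation of 4-alkyl-2,6-dialkoxyphenols to quinone methides and their capture by alcohols, used here intramolecularly. The pyran closes in the 6-exo-trig mode, whereas the C3 hydroxyl would have to close an oxetane and should not compete. The new stereocentre C2 is controlled by the two carbinol centres: because the diol is anti, the chain to ring B and the C3 hydroxyl can both be equatorial in the chair-like transition state, and the flat quinone methide takes the third equatorial position, which leads to the all-cis (2S,4R,6S) ether. This isomer is also the most stable one, and under PPTS a C2 epimer can re-ionise to the para-hydroxybenzyl cation and re-close, so kinetic and thermodynamic control point the same way. The step needs site-selective oxidation, which the substrate secures because ring A alone has a free para-hydroxyl while ring B and the meta-oxygen are benzyl ethers that Ag2O leaves alone. High dilution favours ring closure over dimerisation of 15, and the small excess of oxidant guards 16, which still has a para-hydroxybenzylic hydrogen, against a second oxidation.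

**Step 7**
Reactants: 16 (2S,4R,6S)-2-[3-(benzyloxy)-4-hydroxy-5-methoxyphenyl]-6-{2-[4-(benzyloxy)phenyl]ethyl}tetrahydro-2H-pyran-4-ol
Product: 17 (2S,4R,6S)-2-(3,4-dihydroxy-5-methoxyphenyl)-6-[2-(4-hydroxyphenyl)ethyl]tetrahydro-2H-pyran-4-ol
Conditions: H2 (1 atm), 10% Pd/C, EtOAc–MeOH, 23 °C
Reagents that add atoms: none
Why: Hydrogenolysis of aryl benzyl ethers on Pd/C; these O–CH2Ph bonds should be cleaved much faster than the secondary, dialkyl-type benzylic O1–C2 bond in a neutral solvent, and no stereocentre is touched.

## Compound list

1 | pentane-2,4-dione | CC(=O)CC(C)=O | starting material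
2 | 4-(benzyloxy)benzyl chloride | ClCc1ccc(OCc2ccccc2)cc1 | starting material
3 | dilithium dianion of pentane-2,4-dione | [Li+].[Li+].C=C([O-])C=C(C)[O-] | intermediate (not isolated)
4 | 6-[4-(benzyloxy)phenyl]hexane-2,4-dione | CC(=O)CC(=O)CCc1ccc(OCc2ccccc2)cc1 | intermediate
5 | 3,4-dihydroxy-5-methoxybenzaldehyde | COc1cc(C=O)cc(O)c1O | starting material
6 | disodium 5-formyl-3-methoxybenzene-1,2-diolate | [Na+].[Na+].COc1cc(C=O)cc([O-])c1[O-] | intermediate (not isolated)
7 | 3-(benzyloxy)-4-hydroxy-5-methoxybenzaldehyde | COc1cc(C=O)cc(OCc2ccccc2)c1O | intermediate
8 | dibutoxyboron chelate of 4 | CCCCO[B-]1(OCCCC)OC(C)=CC(CCc2ccc(OCc3ccccc3)cc2)=[O+]1 | intermediate (not isolated)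
9 | dibutoxyboron chelate of 10 | CCCCO[B-]1(OCCCC)OC(/C=C/c2cc(OC)c(O)c(OCc3ccccc3)c2)=CC(CCc2ccc(OCc3ccccc3)cc2)=[O+]1 | intermediate (not isolated)
10 | (E)-1-[3-(benzyloxy)-4-hydroxy-5-methoxyphenyl]-7-[4-(benzyloxy)phenyl]hept-1-ene-3,5-dione | COc1cc(/C=C/C(=O)CC(=O)CCc2ccc(OCc3ccccc3)cc2)cc(OCc2ccccc2)c1O | intermediate
11 | 1-[3-(benzyloxy)-4-hydroxy-5-methoxyphenyl]-7-[4-(benzyloxy)phenyl]heptane-3,5-dione | COc1cc(CCC(=O)CC(=O)CCc2ccc(OCc3ccccc3)cc2)cc(OCc2ccccc2)c1O | intermediate
12 | (5S)-1-[3-(benzyloxy)-4-hydroxy-5-methoxyphenyl]-7-[4-(benzyloxy)phenyl]-5-hydroxyheptan-3-one | COc1cc(CCC(=O)C[C@@H](O)CCc2ccc(OCc3ccccc3)cc2)cc(OCc2ccccc2)c1O | intermediate (not isolated)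
13 | (3S)-1-[3-(benzyloxy)-4-hydroxy-5-methoxyphenyl]-7-[4-(benzyloxy)phenyl]-3-hydroxyheptan-5-one (locants counted from ring A) | COc1cc(CC[C@H](O)CC(=O)CCc2ccc(OCc3ccccc3)cc2)cc(OCc2ccccc2)c1O | intermediate (not isolated)
14 | (3S,5S)-1-[3-(benzyloxy)-4-hydroxy-5-methoxyphenyl]-7-[4-(benzyloxy)phenyl]heptane-3,5-diol | COc1cc(CC[C@H](O)C[C@@H](O)CCc2ccc(OCc3ccccc3)cc2)cc(OCc2ccccc2)c1O | intermediate
15 | 2-(benzyloxy)-4-{(3S,5S)-7-[4-(benzyloxy)phenyl]-3,5-dihydroxyheptylidene}-6-methoxycyclohexa-2,5-dien-1-one (either alkene geometry) | O=C1C(OC)=CC(=CC[C@H](O)C[C@@H](O)CCc2ccc(OCc3ccccc3)cc2)C=C1OCc1ccccc1 | intermediate (not isolated)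
16 | (2S,4R,6S)-2-[3-(benzyloxy)-4-hydroxy-5-methoxyphenyl]-6-{2-[4-(benzyloxy)phenyl]ethyl}tetrahydro-2H-pyran-4-ol | COc1cc([C@@H]2C[C@H](O)C[C@H](CCc3ccc(OCc4ccccc4)cc3)O2)cc(OCc2ccccc2)c1O | intermediate
17 | (2S,4R,6S)-2-(3,4-dihydroxy-5-methoxyphenyl)-6-[2-(4-hydroxyphenyl)ethyl]tetrahydro-2H-pyran-4-ol | COc1cc([C@@H]2C[C@H](O)C[C@H](CCc3ccc(O)cc3)O2)cc(O)c1O | target

## Step count and least certain steps

Total: 7 steps. Longest linear sequence: 6 steps (steps 1, 3, 4, 5, 6, 7; the branch through step 2 is equally long).

**Step 6 (key step).** Most likely to go wrong: a second oxidation at C2 of the product (16 keeps a para-hydroxybenzylic hydrogen), intermolecular capture of 15 by another molecule or by water, and incomplete equilibration at C2. Fallback, from 14 back to 16, separates oxidation from ring closure. 14 is oxidised with Ag2O in CH2Cl2–MeOH so that 15 is trapped at once by the solvent as the benzylic methyl ether, the 1-methoxy derivative of 14 F1 (both C1 epimers). F1 is then treated with catalytic camphorsulfonic acid in dry CH2Cl2 over 5 Å sieves: it ionises to the para-hydroxybenzyl cation, the C5 hydroxyl closes the ring under thermodynamic control, and the methanol is taken up by the sieves, giving 16.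

**Step 2.** Most likely to go wrong: benzylation of the para-oxygen, or of both oxygens, if the dianion is not fully formed. Fallback, from 5 back to 7, uses the acidity order instead. MOMCl (1 equiv) and i-Pr2NEt alkylate the more acidic para-hydroxyl to give 3-hydroxy-5-methoxy-4-(methoxymethoxy)benzaldehyde F2; BnBr and K2CO3 in DMF give 3-(benzyloxy)-5-methoxy-4-(methoxymethoxy)benzaldehyde F3; HCl in MeOH removes the acetal and gives 7.

**Step 3.** Most likely to go wrong: loss of site selectivity (condensation at the C5 methylene, or at the central carbon if chelation is incomplete) and sluggish reaction of the electron-rich aldehyde. Fallback, from 7 and 4 back to 11 (so step 4 is bypassed as well), replaces condensation by alkylation. 7 is silylated (TIPSCl, imidazole, DMF) to 3-(benzyloxy)-5-methoxy-4-(triisopropylsilyloxy)benzaldehyde F4, reduced with NaBH4 to [3-(benzyloxy)-5-methoxy-4-(triisopropylsilyloxy)phenyl]methanol F5 and converted with PBr3 into the corresponding benzyl bromide F6. 4 is deprotonated twice with LiN(i-Pr)2 to the dilithium dianion of 4 F7, which is alkylated at its terminal carbon by F6 to give the triisopropylsilyl ether of 11 F8. Bu4NF buffered with AcOH removes the silyl group and gives 11.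

**Step 4.** Most likely to go wrong: partial hydrogenolysis of the aryl benzyl ethers if the catalyst is too lightly poisoned, or stalled alkene reduction if it is too heavily poisoned; sulfide carried forward would also poison the ruthenium catalyst of step 5, so 11 must be purified. Fallback, from 10 back to 11, is a metal-free reduction: diimide F9, generated in the flask from 2-nitrobenzenesulfonohydrazide and Et3N, transfers two hydrogens to the C=C bond in a concerted way and cannot cleave C–O bonds.

**Step 7.** Most likely to go wrong: reductive opening of the pyran at the benzylic O1–C2 bond in competition with O-debenzylation, and air oxidation of the liberated catechol during isolation. Fallback, from 16 back to 17 with no new compound, is a non-reductive debenzylation: BCl3 and pentamethylbenzene in CH2Cl2 at −78 °C, then methanolysis of the borates. The benzyl cations are taken up by the arene, the methyl ether should not be attacked at this temperature, and ionisation at C2 is disfavoured because the para-oxygen of ring A is bound to boron during the reaction.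

## Further compounds

F1 | step 6 | 1-methoxy derivative of 14, (3R,5S) by CIP with C3 and C5 unchanged in space, both C1 epimers | COc1cc(C(OC)C[C@H](O)C[C@@H](O)CCc2ccc(OCc3ccccc3)cc2)cc(OCc2ccccc2)c1O
F2 | step 2 | 3-hydroxy-5-methoxy-4-(methoxymethoxy)benzaldehyde | COCOc1c(O)cc(C=O)cc1OC
F3 | step 2 | 3-(benzyloxy)-5-methoxy-4-(methoxymethoxy)benzaldehyde | COCOc1c(OCc2ccccc2)cc(C=O)cc1OC
F4 | step 3 | 3-(benzyloxy)-5-methoxy-4-(triisopropylsilyloxy)benzaldehyde | COc1cc(C=O)cc(OCc2ccccc2)c1O[Si](C(C)C)(C(C)C)C(C)C
F5 | step 3 | [3-(benzyloxy)-5-methoxy-4-(triisopropylsilyloxy)phenyl]methanol | COc1cc(CO)cc(OCc2ccccc2)c1O[Si](C(C)C)(C(C)C)C(C)C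
F6 | step 3 | 3-(benzyloxy)-5-methoxy-4-(triisopropylsilyloxy)benzyl bromide | COc1cc(CBr)cc(OCc2ccccc2)c1O[Si](C(C)C)(C(C)C)C(C)C
F7 | step 3 | dilithium dianion of 4 | [Li+].[Li+].C=C([O-])C=C([O-])CCc1ccc(OCc2ccccc2)cc1
F8 | step 3 | 1-[3-(benzyloxy)-5-methoxy-4-(triisopropylsilyloxy)phenyl]-7-[4-(benzyloxy)phenyl]heptane-3,5-dione | COc1cc(CCC(=O)CC(=O)CCc2ccc(OCc3ccccc3)cc2)cc(OCc2ccccc2)c1O[Si](C(C)C)(C(C)C)C(C)C
F9 | step 4 | diimide | N=N
F0 | step 7 | none | none
A1 | alternative 1 | 2-(tert-butyldimethylsilyl)-1,3-dithiane | CC(C)(C)[Si](C)(C)C1SCCCS1
A2 | alternative 1 | (S)-2-{2-[4-(benzyloxy)phenyl]ethyl}oxirane | C1O[C@H]1CCc1ccc(OCc2ccccc2)cc1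
A3 | alternative 1 | (R)-2-[3,4-bis(benzyloxy)-5-methoxyphenyl]oxirane | COc1cc([C@@H]2CO2)cc(OCc2ccccc2)c1OCc1ccccc1
A4 | alternative 1 | (1S,5S)-1-[3,4-bis(benzyloxy)-5-methoxyphenyl]-7-[4-(benzyloxy)phenyl]-5-(tert-butyldimethylsilyloxy)-1-hydroxyheptan-3-one propane-1,3-diyl dithioketal | COc1cc([C@@H](O)CC2(SCCCS2)C[C@@H](O[Si](C)(C)C(C)(C)C)CCc2ccc(OCc3ccccc3)cc2)cc(OCc2ccccc2)c1OCc1ccccc1
A5 | alternative 2 | (1S,3R,5E,7R)-1-[3,4-bis(benzyloxy)-5-methoxyphenyl]-7-[4-(benzyloxy)phenyl]-3-(tert-butyldimethylsilyloxy)hept-5-ene-1,7-diol | COc1cc([C@@H](O)C[C@H](O[Si](C)(C)C(C)(C)C)C/C=C/[C@@H](O)c2ccc(OCc3ccccc3)cc2)cc(OCc2ccccc2)c1OCc1ccccc1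
A6 | alternative 2 | (2S,4R,6R)-2-[3,4-bis(benzyloxy)-5-methoxyphenyl]-6-{(E)-2-[4-(benzyloxy)phenyl]ethenyl}-4-(tert-butyldimethylsilyloxy)tetrahydro-2H-pyran, all-cis | COc1cc([C@@H]2C[C@H](O[Si](C)(C)C(C)(C)C)C[C@H](/C=C/c3ccc(OCc4ccccc4)cc3)O2)cc(OCc2ccccc2)c1OCc1ccccc1
A7 | alternative 3 | (2S,6S)-2-[3,4-bis(benzyloxy)-5-methoxyphenyl]-6-{2-[4-(benzyloxy)phenyl]ethyl}-4-methylidene-1,3-dioxane, cis | COc1cc([C@@H]2OC(=C)C[C@H](CCc3ccc(OCc4ccccc4)cc3)O2)cc(OCc2ccccc2)c1OCc1ccccc1
A8 | alternative 3 | (2S,6S)-2-[3,4-bis(benzyloxy)-5-methoxyphenyl]-6-{2-[4-(benzyloxy)phenyl]ethyl}tetrahydro-4H-pyran-4-one, cis | COc1cc([C@@H]2CC(=O)C[C@H](CCc3ccc(OCc4ccccc4)cc3)O2)cc(OCc2ccccc2)c1OCc1ccccc1
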